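Rings: A and C are the two 1-alkyl-3-aryloxy-4,5-dihydroxybenzene rings, B is the para-phenylene (ether O on C1, CH2 on C4), D is the meta-phenylene; the 19-membered ring runs A–O–B–CH2CH2–C–O–D–CH2CH2–A.
Cuts, in retrosynthetic order: the four O–CH3 bonds of a tetramethyl ether; the ring B C4–CH2 bond of the B–CH2CH2–C bridge (opens the macrocycle); the ring D C3–CH2 bond of the D–CH2CH2–A bridge; the two diaryl ether O–C bonds to rings B and D.
Enabling feature: each ArCH2–CH2Ar' bridge is a masked pair of a vinyl group (on ring C, on ring A) and an aryl halide (C4–Br of ring B para to the ether oxygen, C3–I of ring D), so hydroboration and B-alkyl Suzuki coupling give the saturated bridge directly, and both vinyl rings are one and the same vinylphenol.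
Forward: aldehyde 1 → vinylphenol 2 (rings A and C); 2 + boronic acid 3 → ether 4 (A–O–B); 2 + boronic acid 5 → ether 6 (C–O–D); 4 + 6 → borane 7 → open-chain 8 (bridge D–A); 8 → borane 9 → macrocycle 10 (bridge B–C, ring closure); 10 → boronate 11 → target 12.
Stereochemistry: none to set; the target has no stereocentre and no stereogenic double bond.

Key step: step 5

Remark: compounds 1, 3 and 5 are taken as commercial; 9-BBN = 9-borabicyclo[3.3.1]nonane, dppf = 1,1'-bis(diphenylphosphino)ferrocene.

Step 1
Reactants: 1 3-hydroxy-4,5-dimethoxybenzaldehyde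
Product: 2 2,3-dimethoxy-5-vinylphenol
Conditions: Ph3PCH3Br (2.5 equiv), KOtBu (2.5 equiv), THF, 0 °C to rt; aq. NH4Cl work-up
Reagents that add atoms: methyltriphenylphosphonium bromide, C[P+](c1ccccc1)(c1ccccc1)c1ccccc1.[Br-]
Why: Wittig methylenation, in which the extra equivalent of base covers the phenol (its oxide is meta to the aldehyde and does not deactivate it) and the ylide should turn the aldehyde into the terminal alkene without creating a stereocentre.

Step 2
Reactants: 2 2,3-dimethoxy-5-vinylphenol; 3 4-bromophenylboronic acid (2 equiv)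
Product: 4 1-(4-bromophenoxy)-2,3-dimethoxy-5-vinylbenzene
Conditions: Cu(OAc)2 (0.2 equiv), pyridine (3 equiv), 4 Å molecular sieves, O2 (1 atm), CH2Cl2, rt
Reagents that add atoms: none
Why: Chan–Lam oxidative C–O coupling, in which the aryl group passes from boron to the copper phenoxide and reductive elimination from trivalent copper should give the diaryl ether at room temperature, where the aryl bromide and the vinyl group are inert.

Step 3
Reactants: 2 2,3-dimethoxy-5-vinylphenol; 5 3-iodophenylboronic acid (2 equiv)
Product: 6 1-(3-iodophenoxy)-2,3-dimethoxy-5-vinylbenzene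
Conditions: Cu(OAc)2 (0.2 equiv), pyridine (3 equiv), 4 Å molecular sieves, O2 (1 atm), CH2Cl2, rt
Reagents that add atoms: none
Why: Chan–Lam oxidative C–O coupling as in step 2, which should leave the C–I bond untouched because copper-mediated coupling of aryl iodides with phenols needs heat and a stronger base.

Step 4
Reactants: 4 1-(4-bromophenoxy)-2,3-dimethoxy-5-vinylbenzene (1.2 equiv); 6 1-(3-iodophenoxy)-2,3-dimethoxy-5-vinylbenzene (1.0 equiv)
Product: 8 1-(4-bromophenoxy)-5-{2-[3-(2,3-dimethoxy-5-vinylphenoxy)phenyl]ethyl}-2,3-dimethoxybenzene, via B-alkyl-9-BBN adduct 7 (not isolated)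
Conditions: 4, 9-BBN dimer (0.55 equiv), THF, 0 °C to rt; aq. Cs2CO3, rt, 30 min; then 6, Pd(dppf)Cl2 (5 mol %), AsPh3 (10 mol %), DMF, rt
Reagents that add atoms: none
Why: Hydroboration followed by B-alkyl Suzuki–Miyaura coupling, in which 9-BBN puts boron on the terminal carbon of the vinyl group of 4 and zerovalent palladium at room temperature should insert into the C–I bond of 6 much faster than into the electron-rich C–Br bond of ring B, while the vinyl group of 6 stays untouched because 4 is kept in excess over B–H and the base quench precedes the addition of 6.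

Step 5
Reactants: 8 1-(4-bromophenoxy)-5-{2-[3-(2,3-dimethoxy-5-vinylphenoxy)phenyl]ethyl}-2,3-dimethoxybenzene
Product: 10 macrocyclic tetramethyl ether of the target, via B-alkyl-9-BBN adduct 9 (not isolated)
Conditions: 9-BBN dimer (0.75 equiv), THF, rt; then syringe-pump addition over 12 h to Pd(dppf)Cl2 (15 mol %), AsPh3 (30 mol %), Cs2CO3 (4 equiv), THF/DMF/H2O, 65 °C, final concentration about 1 mM
Reagents that add atoms: none
Why: 9-BBN adds its boron to the terminal carbon of the ring C vinyl group of 8 to give the primary alkylborane 9, whose hydroxide-activated borate hands the CH2 group to the arylpalladium bromide that zerovalent palladium forms at C4 of ring B, and reductive elimination then joins that CH2 to ring B. The closest known reaction type is the intramolecular B-alkyl Suzuki–Miyaura coupling of an alkyl-9-BBN with an aryl or vinyl halide, a known way to close cyclophane and other macrocyclic rings. The single ring formed is the 19-membered macrocycle, closed by reductive elimination from a 20-membered aryl(alkyl)palladium metallacycle, with the new bond exocyclic to ring B and the bridge already saturated, so that no strained alkene or alkyne has to be held in the ring. No stereocentre is created. The step needs terminal regioselectivity in the hydroboration (secured by the bulk of 9-BBN on a monosubstituted styrene), ring closure over chain growth (secured by slow addition at high dilution and by the two ether oxygens and the meta-linked rings A, C and D, which let the chain fold back) and reductive elimination over beta-hydride elimination (secured by the wide bite angle of dppf). Chemoselectivity is not an issue, since the ring B bromide is the only halide and the ring C vinyl group the only alkene left in 8.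

Step 6
Reactants: 10 macrocyclic tetramethyl ether of the target
Product: 12 macrocyclic bis(bibenzyl) tetraphenol CNP0511668.0, via bis(bromoboronate) 11 (not isolated)
Conditions: BBr3 (10 equiv), CH2Cl2, −78 °C to rt; then ice-water under argon
Reagents that add atoms: none
Why: Lewis-acid cleavage of aryl methyl ethers, in which BBr3 binds each methoxy oxygen and bromide removes the methyl group by SN2, the two catechols being held as cyclic bromoboronates until hydrolysis, while the diaryl ether bonds have no SN2-capable carbon and should survive.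

Compound list
1 | 3-hydroxy-4,5-dimethoxybenzaldehyde | O=Cc1cc(O)c(OC)c(OC)c1 | starting material
2 | 2,3-dimethoxy-5-vinylphenol | C=Cc1cc(O)c(OC)c(OC)c1 | intermediate
3 | 4-bromophenylboronic acid | OB(O)c1ccc(Br)cc1 | starting material
4 | 1-(4-bromophenoxy)-2,3-dimethoxy-5-vinylbenzene | C=Cc1cc(OC)c(OC)c(c1)Oc1ccc(Br)cc1 | intermediate
5 | 3-iodophenylboronic acid | OB(O)c1cccc(I)c1 | starting material
6 | 1-(3-iodophenoxy)-2,3-dimethoxy-5-vinylbenzene | C=Cc1cc(OC)c(OC)c(c1)Oc1cccc(I)c1 | intermediate
7 | 9-{2-[3-(4-bromophenoxy)-4,5-dimethoxyphenyl]ethyl}-9-borabicyclo[3.3.1]nonane (formed in the flask, not isolated) | COc1cc(CCB2C3CCCC2CCC3)cc(Oc2ccc(Br)cc2)c1OC | intermediate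
8 | 1-(4-bromophenoxy)-5-{2-[3-(2,3-dimethoxy-5-vinylphenoxy)phenyl]ethyl}-2,3-dimethoxybenzene | C=Cc1cc(OC)c(OC)c(c1)Oc1cccc(c1)CCc1cc(OC)c(OC)c(c1)Oc1ccc(Br)cc1 | intermediate
9 | 9-[2-(3-{3-[2-(3-(4-bromophenoxy)-4,5-dimethoxyphenyl)ethyl]phenoxy}-4,5-dimethoxyphenyl)ethyl]-9-borabicyclo[3.3.1]nonane (formed in the flask, not isolated) | COc1cc(CCB2C3CCCC2CCC3)cc(Oc2cccc(CCc3cc(OC)c(OC)c(Oc4ccc(Br)cc4)c3)c2)c1OC | intermediate
10 | macrocyclic tetramethyl ether of the target (19-membered ring) | COc1cc2cc(c1OC)Oc1ccc(cc1)CCc1cc(OC)c(OC)c(c1)Oc1cccc(c1)CC2 | intermediate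
11 | macrocycle with both catechols as cyclic 2-bromo-1,3,2-dioxaborole esters (formed in the flask, not isolated) | BrB1Oc2cc3cc(c2O1)Oc4ccc(cc4)CCc5cc6OB(Br)Oc6c(c5)Oc7cccc(c7)CC3 | intermediate
12 | macrocyclic bis(bibenzyl) tetraphenol CNP0511668.0 | Oc1cc2cc(c1O)Oc1ccc(cc1)CCc1cc(O)c(O)c(c1)Oc1cccc(c1)CC2 | target

Total step count: 6. Longest linear sequence: 5 steps (steps 1, 2, 4, 5 and 6; step 3 is the side branch).

Steps most likely to fail

Step 5. Chain growth between molecules may outrun ring closure, and protodeboronation or beta-hydride elimination of the alkylpalladium intermediate may take over at the low concentration needed. Fallback: setting out from 8, the same ring B C4–carbon bond would be made by an intramolecular Mizoroki–Heck reaction of the aryl bromide with the ring C vinyl group (Pd(OAc)2, P(o-tol)3, K2CO3, DMF, 100 °C, high dilution). This should give the macrocyclic (E)-stilbene tetramethyl ether F1. Hydrogenation of its double bond (H2, Pd/C, EtOAc) then comes back to the route at 10.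

Step 4. Chemoselectivity may be lost, either by insertion of palladium into the C–Br bond of ring B (self-coupling of the borane) or by hydroboration of the vinyl group of 6 by unquenched B–H. Fallback: setting out from 2, the phenol is silylated (TIPSCl, imidazole, DMF) to triisopropyl(2,3-dimethoxy-5-vinylphenoxy)silane F2. This is hydroborated with 9-BBN to its B-alkyl-9-BBN adduct F3 and coupled with 6 under the conditions of step 4, now with no aryl bromide in the flask, to give the bibenzyl silyl ether F4. TBAF in THF frees the ring A phenol F5, and a Chan–Lam coupling of it with 3 (Cu(OAc)2, pyridine, O2, CH2Cl2, rt) puts ring B on last and comes back to the route at 8.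

Step 2. Aryl transfer to the phenol flanked by a methoxy group may be slow, so that protodeboronation and homocoupling of the boronic acid and copper-promoted oligomerization of the vinylphenol take over. Fallback: setting out from 1, before the vinyl group exists, an Ullmann-type C–O coupling with 1-bromo-4-iodobenzene (Brc1ccc(I)cc1; CuI, picolinic acid, K3PO4, DMSO, 90 °C) should react at the C–I bond only and give 3-(4-bromophenoxy)-4,5-dimethoxybenzaldehyde F6. Wittig methylenation (Ph3PCH3Br, KOtBu, THF) then comes back to the route at 4.

Further compounds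
F1 | step 5 | macrocyclic (E)-stilbene tetramethyl ether | COc1cc2cc(c1OC)Oc1ccc(cc1)/C=C/c1cc(OC)c(OC)c(c1)Oc1cccc(c1)CC2
F2 | step 4 | triisopropyl(2,3-dimethoxy-5-vinylphenoxy)silane | C=Cc1cc(OC)c(OC)c(c1)O[Si](C(C)C)(C(C)C)C(C)C
F3 | step 4 | 9-{2-[3,4-dimethoxy-5-(triisopropylsilyloxy)phenyl]ethyl}-9-borabicyclo[3.3.1]nonane | COc1cc(CCB2C3CCCC2CCC3)cc(O[Si](C(C)C)(C(C)C)C(C)C)c1OC
F4 | step 4 | {5-[2-(3-(2,3-dimethoxy-5-vinylphenoxy)phenyl)ethyl]-2,3-dimethoxyphenoxy}triisopropylsilane | C=Cc1cc(OC)c(OC)c(c1)Oc1cccc(c1)CCc1cc(OC)c(OC)c(c1)O[Si](C(C)C)(C(C)C)C(C)C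
F5 | step 4 | 5-{2-[3-(2,3-dimethoxy-5-vinylphenoxy)phenyl]ethyl}-2,3-dimethoxyphenol | C=Cc1cc(OC)c(OC)c(c1)Oc1cccc(c1)CCc1cc(O)c(OC)c(OC)c1
F6 | step 2 | 3-(4-bromophenoxy)-4,5-dimethoxybenzaldehyde | O=Cc1cc(OC)c(OC)c(c1)Oc1ccc(Br)cc1
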